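**Plan**
- Cuts: first C2–Br and C2'–Br (back to C2–SnBu3 and C2'–H), then C2–C3 and C2'–C3' of both pyrrole rings together, and last the two aryl–CH= bonds of the stilbene that results.
- Enabling feature: C2 and C2' are each bonded to the ring nitrogen, to C3/C3' and to one heteroatom, which is the pattern an aryl isocyanide carbon acquires by radical 1,1-addition. C3–C3' joins two carbons that sit on C3a and C3a' of the benzo rings, so it is the central bond of a 2,2'-diisocyanostilbene.
- Forward: both dibromobenzo rings come ready-made from 3,4-dibromoaniline (iodination ortho to N, then N-formylation). They are joined through a CH=CH unit by a twofold Stille coupling, and the formamides are dehydrated.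
- One tin hydride chain closes pyrrole ring A (C2–C3) and, through the benzylic radical left behind, pyrrole ring B (C2'–C3'). NBS then replaces tin at C2 and hydrogen at C2' by bromine.
- Stereochemistry: the target has no stereocentre. The E alkene comes from the distannylethene and is consumed, and the two sp3 carbons made in the cascade are erased by tautomerisation.

Key step: step 5

Assumption: the target SMILES carries no descriptor for the C3–C3' axis, so the biaryl is treated as racemic or freely rotating and no axial control is attempted.

Step 1
Reactants: 1 3,4-dibromoaniline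
Product: 2 4,5-dibromo-2-iodoaniline
Conditions: NIS (1.0 equiv), AcOH, rt, dark
Reagents that add atoms: N-iodosuccinimide, O=C1CCC(=O)N1I
Why: Electrophilic aromatic iodination: the amino group directs ortho and para, the para position carries bromine and C2 is squeezed between NH2 and Br, so iodine should enter at C6, the usual outcome for 3,4-dihaloanilines.

Step 2
Reactants: 2 4,5-dibromo-2-iodoaniline
Product: 3 N-(4,5-dibromo-2-iodophenyl)formamide
Conditions: HCO2H/Ac2O (premixed, 55 °C), then 2, THF, 0 °C to rt
Reagents that add atoms: acetic formic anhydride, CC(=O)OC=O (made from formic acid, O=CO, and acetic anhydride, CC(=O)OC(C)=O)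
Why: N-Formylation by a mixed anhydride: the formyl carbonyl is the more electrophilic one and acylates even weakly nucleophilic haloanilines, which installs the carbon that becomes C2/C2' and masks the amine before the palladium step.

Step 3
Reactants: 3 N-(4,5-dibromo-2-iodophenyl)formamide (2 equiv); 4 (E)-1,2-bis(tributylstannyl)ethene (1 equiv)
Product: 6 (E)-N,N'-[ethene-1,2-diylbis(4,5-dibromo-2,1-phenylene)]diformamide, via monocoupled vinylstannane 5 (not isolated)
Conditions: Pd2(dba)3 (2.5 mol %), AsPh3 (20 mol %), CuI (10 mol %), DMF, rt to 45 °C; product collected by precipitation and washed free of tin with hexane/Et2O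
Reagents that add atoms: none
Why: Twofold Stille coupling: zerovalent palladium should insert into C–I well before C–Br at this temperature, alkenylstannanes transfer with retention of geometry, and 1,2-distannylethene is an established two-carbon linchpin for symmetrical E-stilbenes.

Step 4
Reactants: 6 (E)-N,N'-[ethene-1,2-diylbis(4,5-dibromo-2,1-phenylene)]diformamide
Product: 8 (E)-1,2-bis(4,5-dibromo-2-isocyanophenyl)ethene, via half-dehydrated formamide isocyanide 7 (not isolated)
Conditions: POCl3 (3 equiv), Et3N (10 equiv), THF, −20 to 0 °C; aq Na2CO3; short Et3N-deactivated silica plug, used promptly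
Reagents that add atoms: none
Why: Dehydration of formamides to isocyanides: O-phosphorylation by POCl3 and amine-induced elimination turn each NHCHO into N≡C below room temperature without touching the alkene or the aryl bromides, the standard access to 2-alkenylaryl isocyanides.

Step 5
Reactants: 8 (E)-1,2-bis(4,5-dibromo-2-isocyanophenyl)ethene; 9 tributyltin hydride
Product: 11 5,5',6,6'-tetrabromo-2-(tributylstannyl)-1H,1'H-3,3'-biindole, via bis(3H-indole) tautomer 10 (not isolated)
Conditions: 9 (1.0 equiv, syringe pump over 3 h), Et3B (0.3 equiv, in portions), trace air, toluene (0.01 M), 0 °C to rt; evaporation, plug of Et3N-deactivated silica, carried on without further purification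
Reagents that add atoms: none
Why: Proposed new method: ethyl radicals from Et3B and O2 abstract hydrogen from 9 and the tributylstannyl radical adds to one isocyanide carbon of the symmetrical 8; the α-stannylimidoyl radical attacks the alkene carbon bonded to its own arene (C2–C3), the benzylic radical thus placed on the other alkene carbon attacks the terminal carbon of the ortho isocyanide on the second arene (C2'–C3'), and the cyclic imidoyl radical takes hydrogen from 9 to give 10 and a new stannyl radical. The closest known reaction type is the tin hydride cyclisation of 2-alkenylaryl isocyanides to 2-stannylindoles (Fukuyama indole synthesis), which covers the first ring only, whereas five-ring closure of a benzylic carbon onto an ortho isocyanide has only an anionic counterpart, the Ito–Saegusa indole synthesis. Ring A closes 5-exo-trig and ring B 5-endo-dig as a 1,1-addition at the isocyanide carbon, which should be feasible because radical and acceptor are held ortho on one benzene ring, and which, if only about thermoneutral, is pulled forward by fast hydrogen capture of the σ-type imidoyl radical and by aromatisation. The two sp3 centres at C3 and C3' of 10 need no control, since twofold imine-to-enamine tautomerisation to 11 removes them, and the alkene geometry of 8 is already lost at the radical stage. In the first closure 5-exo should beat 6-endo because only it gives a benzylic radical, and the second closure should beat premature reduction because benzylic radicals take hydrogen from tin hydride slowly and 9 is kept dilute by slow addition. Stannyl radicals must add to isocyanide carbon rather than abstract aryl bromine, which is favoured by the expected lower barrier of the addition, by its rapid 5-exo capture, by the low temperature that Et3B initiation allows, and by limiting 9 to one equivalent so that 11, which has no isocyanide left, does not meet excess stannyl radicals.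

Step 6
Reactants: 11 5,5',6,6'-tetrabromo-2-(tributylstannyl)-1H,1'H-3,3'-biindole
Product: 13 2,2',5,5',6,6'-hexabromo-1H,1'H-3,3'-biindole, via 2,5,5',6,6'-pentabromo-3,3'-biindole 12 (not isolated)
Conditions: NBS (2.05 equiv), THF, −78 to 0 °C, dark; aq Na2S2O3/NaHCO3
Reagents that add atoms: N-bromosuccinimide, O=C1CCC(=O)N1Br
Why: Bromodestannylation followed by electrophilic 2-bromination of a 3-substituted indole: the C2–Sn bond is the most nucleophilic site and is substituted ipso, the second equivalent then brominates C2', the only free pyrrole position, the dibrominated benzo rings are too deactivated to compete, and any material that has lost tin to adventitious acid is carried to the same product.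

**Compound list**
1 | 3,4-dibromoaniline | Nc1ccc(Br)c(Br)c1 | starting material
2 | 4,5-dibromo-2-iodoaniline | Nc1cc(Br)c(Br)cc1I | intermediate
3 | N-(4,5-dibromo-2-iodophenyl)formamide | O=CNc1cc(Br)c(Br)cc1I | intermediate
4 | (E)-1,2-bis(tributylstannyl)ethene | CCCC[Sn](CCCC)(CCCC)/C=C/[Sn](CCCC)(CCCC)CCCC | starting material
5 | (E)-N-{4,5-dibromo-2-[2-(tributylstannyl)ethenyl]phenyl}formamide (not isolated) | O=CNc1cc(Br)c(Br)cc1/C=C/[Sn](CCCC)(CCCC)CCCC | intermediate
6 | (E)-N,N'-[ethene-1,2-diylbis(4,5-dibromo-2,1-phenylene)]diformamide | O=CNc1cc(Br)c(Br)cc1/C=C/c1cc(Br)c(Br)cc1NC=O | intermediate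
7 | (E)-N-{4,5-dibromo-2-[2-(4,5-dibromo-2-isocyanophenyl)ethenyl]phenyl}formamide (not isolated) | O=CNc1cc(Br)c(Br)cc1/C=C/c1cc(Br)c(Br)cc1[N+]#[C-] | intermediate
8 | (E)-1,2-bis(4,5-dibromo-2-isocyanophenyl)ethene | [C-]#[N+]c1cc(Br)c(Br)cc1/C=C/c1cc(Br)c(Br)cc1[N+]#[C-] | intermediate
9 | tributyltin hydride | CCCC[SnH](CCCC)CCCC | starting material
10 | 5,5',6,6'-tetrabromo-2-(tributylstannyl)-3H,3'H-3,3'-biindole (transient, C3/C3' configuration undefined, not isolated) | CCCC[Sn](CCCC)(CCCC)C1=Nc2cc(Br)c(Br)cc2C1C1C=Nc2cc(Br)c(Br)cc12 | intermediate
11 | 5,5',6,6'-tetrabromo-2-(tributylstannyl)-1H,1'H-3,3'-biindole | CCCC[Sn](CCCC)(CCCC)c1[nH]c2cc(Br)c(Br)cc2c1-c1c[nH]c2cc(Br)c(Br)cc12 | intermediate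
12 | 2,5,5',6,6'-pentabromo-1H,1'H-3,3'-biindole (not isolated) | Brc1[nH]c2cc(Br)c(Br)cc2c1-c1c[nH]c2cc(Br)c(Br)cc12 | intermediate
13 | 2,2',5,5',6,6'-hexabromo-1H,1'H-3,3'-biindole | Brc1cc2[nH]c(Br)c(-c3c(Br)[nH]c4cc(Br)c(Br)cc34)c2cc1Br | target

Total step count: 6. Longest linear sequence: 6 steps (1 to 13).

**Steps most likely to fail**

Step 5. Four processes threaten the cascade:
- Hydrogen transfer to the benzylic radical may come before the second closure.
- Stannyl radicals may abstract bromine from the arenes.
- The isocyanide may sequester the borane initiator.
- The chain may collapse because the stabilised benzylic radical propagates slowly.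

The fallback gives up radicals and changes the oxidation level of the two-carbon bridge. It sets out from 6. Diimide reduction (TsNHNH2, NaOAc, DME/H2O, reflux) spares aryl bromides and should give N,N'-[ethane-1,2-diylbis(4,5-dibromo-2,1-phenylene)]diformamide F1. Dehydration with POCl3/Et3N as in step 4 should give 1,2-bis(4,5-dibromo-2-isocyanophenyl)ethane F2, an isomer of the biindole core. Excess lithium 2,2,6,6-tetramethylpiperidide in THF, added at −78 °C so that benzylic deprotonation outruns metalation next to bromine and then warmed to rt, should bring about two successive Ito–Saegusa closures. In each one a benzylic anion attacks its ortho isocyanide carbon, and the product is 5,5',6,6'-tetrabromo-1H,1'H-3,3'-biindole F3. Two equivalents of NBS under the conditions of step 6 brominate C2 and C2', and the route is rejoined at 13.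

Step 3. Three processes could erode the twofold coupling:
- Oxidative addition into C–Br once the iodide runs low, with oligomerisation.
- Stalling after the first coupling, because 5 is a more hindered stannane.
- Protodestannylation of 5.

The fallback builds the alkene by metathesis instead of using a linchpin coupling. It sets out from 3. A single Suzuki–Miyaura vinylation (potassium vinyltrifluoroborate, PdCl2(dppf), Et3N, n-PrOH, 70 °C) should give N-(4,5-dibromo-2-ethenylphenyl)formamide F4. Self-metathesis of F4 with the second-generation Hoveyda–Grubbs catalyst in refluxing CH2Cl2 is driven by loss of ethene and by precipitation of the sparingly soluble E product, and it comes back to the route at 6.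

Step 6. Three processes could spoil the endgame:
- Oxidation of the electron-rich biindole core by NBS in place of substitution.
- Stalling after the first bromination, because the pentabromide is deactivated.
- Acid-induced decay of the N–H 2-bromoindole units.

The fallback replaces electrophilic attack by C–H borylation and halodeboronation. It sets out from 11. Protodestannylation with CF3CO2H in CH2Cl2 should give 5,5',6,6'-tetrabromo-1H,1'H-3,3'-biindole F3. Iridium-catalysed borylation ([Ir(OMe)(cod)]2, 4,4'-di-tert-butyl-2,2'-bipyridine, B2pin2, THF, 60 °C) goes to C2 on N–H indoles and avoids positions ortho to bromine. It should give 5,5',6,6'-tetrabromo-2,2'-bis(4,4,5,5-tetramethyl-1,3,2-dioxaborolan-2-yl)-1H,1'H-3,3'-biindole F5. CuBr2 in MeOH/H2O then exchanges boron for bromine and returns to the route at 13.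

**Further compounds**
F1 | step 5 | N,N'-[ethane-1,2-diylbis(4,5-dibromo-2,1-phenylene)]diformamide | O=CNc1cc(Br)c(Br)cc1CCc1cc(Br)c(Br)cc1NC=O
F2 | step 5 | 1,2-bis(4,5-dibromo-2-isocyanophenyl)ethane | [C-]#[N+]c1cc(Br)c(Br)cc1CCc1cc(Br)c(Br)cc1[N+]#[C-]
F3 | step 5 | 5,5',6,6'-tetrabromo-1H,1'H-3,3'-biindole | Brc1cc2[nH]cc(-c3c[nH]c4cc(Br)c(Br)cc34)c2cc1Br
F4 | step 3 | N-(4,5-dibromo-2-ethenylphenyl)formamide | C=Cc1cc(Br)c(Br)cc1NC=O
F5 | step 6 | 5,5',6,6'-tetrabromo-2,2'-bis(4,4,5,5-tetramethyl-1,3,2-dioxaborolan-2-yl)-1H,1'H-3,3'-biindole | CC1(C)OB(OC1(C)C)c1[nH]c2cc(Br)c(Br)cc2c1-c1c(B2OC(C)(C)C(C)(C)O2)[nH]c2cc(Br)c(Br)cc12
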